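**Retrosynthetic overview**
1. Ugonin G ⇐ tris-MOM flavonol 22 (mild acid methanolysis) ⇐ 2'-hydroxychalcone 21 (Algar–Flynn–Oyamada; the pyranone C ring is formed last) ⇐ acetophenone 18 + aldehyde 20 (Claisen–Schmidt).
2. 18 ⇐ Negishi sp3–sp2 coupling of (R)-α-cyclogeranylzinc iodide 15 with iodoacetophenone 14. The 6- versus 8-regiochemistry is fixed by iodination ortho to the chelated OH of phloroacetophenone, then a TBS/MOM permutation.
3. (R)-α-Cyclogeranyl iodide 10 ⇐ (R)-α-cyclogeraniol 9 ⇐ [2,3]-Wittig–Still rearrangement of the stannylmethyl ether of (S)-2,4,4-trimethylcyclohex-2-enol 5 (1,3-chirality transfer).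
4. 5 ⇐ ketoreductase reduction of achiral enone 4 (the only stereo-defining step) ⇐ Robinson annulation of isobutyraldehyde with ethyl vinyl ketone.
5. Ring order: cyclohexene ring (step 1), aromatic A and B rings purchased, pyranone ring (step 14).

Assumption: an (S)-selective ketoreductase for enone 4 is taken from a commercial KRED screening panel (TBS = tert-butyldimethylsilyl, MOM = methoxymethyl).

**Route**

Step 1
Reactants: 1 isobutyraldehyde; 2 ethyl vinyl ketone
Product: 4 2,4,4-trimethylcyclohex-2-en-1-one, via Michael adduct 2,2-dimethyl-5-oxoheptanal 3 (not isolated)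
Conditions: cat. H2SO4, PhMe, 45 °C then reflux (Dean–Stark)
Reagents that add atoms: none
Why: Acid-catalysed Robinson annulation, in which the enol of the aldehyde adds to the vinyl ketone (Michael addition) and the 1,5-keto-aldehyde closes by intramolecular aldol condensation to the only possible six-membered enone; no stereocenter is formed.

Step 2
Reactants: 4 2,4,4-trimethylcyclohex-2-en-1-one
Product: 5 (1S)-2,4,4-trimethylcyclohex-2-en-1-ol
Conditions: (S)-selective ketoreductase (KRED), NADP+ (cat.), i-PrOH (10 vol%), KPi buffer pH 7, 30 °C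
Reagents that add atoms: none
Why: Enzymatic asymmetric carbonyl reduction, in which the NADPH-dependent ketoreductase delivers hydride to the Re face of the C=O of the achiral enone (1,2-reduction only, C=C untouched) and so sets the first stereocenter as (S), with isopropanol recycling the cofactor.

Step 3
Reactants: 5 (1S)-2,4,4-trimethylcyclohex-2-en-1-ol; 6 tributyl(iodomethyl)stannane
Product: 7 tributyl({[(1S)-2,4,4-trimethylcyclohex-2-en-1-yl]oxy}methyl)stannane
Conditions: KH, 18-crown-6 (cat.), THF, 0 °C→rt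
Reagents that add atoms: none
Why: Williamson etherification of the deprotonated allylic alcohol with the reactive primary iodide; the C–O bond at the stereocenter is not touched.

Step 4
Reactants: 7 tributyl({[(1S)-2,4,4-trimethylcyclohex-2-en-1-yl]oxy}methyl)stannane
Product: 9 [(1R)-2,6,6-trimethylcyclohex-2-en-1-yl]methanol ((R)-α-cyclogeraniol), via lithiomethyl ether 8 (not isolated)
Conditions: n-BuLi, THF, −78→−20 °C; H2O quench
Reagents that add atoms: none
Why: Sn–Li exchange gives the α-alkoxymethyllithium, which undergoes the suprafacial [2,3]-sigmatropic Wittig–Still rearrangement, so the new C–C bond forms at C-3 on the face that carried the oxygen; this relays the (S)-carbinol center into the (R)-configured ring carbon bearing CH2OH while the double bond moves into the α-cyclogeranyl position.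

Step 5
Reactants: 9 [(1R)-2,6,6-trimethylcyclohex-2-en-1-yl]methanol
Product: 10 (6R)-6-(iodomethyl)-1,5,5-trimethylcyclohex-1-ene ((R)-α-cyclogeranyl iodide)
Conditions: PPh3, I2, imidazole, CH2Cl2, 0 °C→rt
Reagents that add atoms: iodine, II
Why: Appel-type iodination by SN2 at the CH2 group under imidazole-buffered conditions, so neither the adjacent stereocenter nor the acid-sensitive trisubstituted alkene is affected.

Step 6
Reactants: 11 2,4,6-trihydroxyacetophenone
Product: 12 1-[2,4-bis(tert-butyldimethylsilyloxy)-6-hydroxyphenyl]ethanone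
Conditions: TBSCl (2.1 equiv), imidazole, CH2Cl2/DMF, 0 °C
Reagents that add atoms: tert-butyldimethylsilyl chloride, CC(C)(C)[Si](C)(C)Cl
Why: Selective O-silylation, in which the para-OH and one ortho-OH react while the last ortho-OH is deactivated by its hydrogen bond to the ketone.

Step 7
Reactants: 12 1-[2,4-bis(tert-butyldimethylsilyloxy)-6-hydroxyphenyl]ethanone
Product: 13 1-[4,6-bis(tert-butyldimethylsilyloxy)-2-hydroxy-3-iodophenyl]ethanone
Conditions: NIS (1.05 equiv), DMF, 0 °C→rt
Reagents that add atoms: N-iodosuccinimide, O=C1CCC(=O)N1I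
Why: Electrophilic aromatic iodination occurs ortho to the free chelated phenol (C-3) because the alternative C-5 is shielded by two flanking OTBS groups.

Step 8
Reactants: 13 1-[4,6-bis(tert-butyldimethylsilyloxy)-2-hydroxy-3-iodophenyl]ethanone
Product: 14 1-[4,6-bis(tert-butyldimethylsilyloxy)-3-iodo-2-(methoxymethoxy)phenyl]ethanone
Conditions: NaH, THF, 0 °C; MOMCl, 0 °C→rt
Reagents that add atoms: chloromethyl methyl ether, COCCl
Why: Williamson-type O-alkylation of the phenol caps, as a MOM ether, the oxygen that will become O-5 of the flavonol.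

Step 9
Reactants: 10 (6R)-6-(iodomethyl)-1,5,5-trimethylcyclohex-1-ene; 14 1-[4,6-bis(tert-butyldimethylsilyloxy)-3-iodo-2-(methoxymethoxy)phenyl]ethanone
Product: 16 1-[4,6-bis(tert-butyldimethylsilyloxy)-2-(methoxymethoxy)-3-{[(1R)-2,6,6-trimethylcyclohex-2-en-1-yl]methyl}phenyl]ethanone, via alkylzinc iodide 15 (not isolated)
Conditions: Zn dust, LiCl, THF, 40 °C; then 14, Pd(OAc)2 (3 mol%), SPhos (6 mol%), THF, 25→50 °C
Reagents that add atoms: none
Why: Negishi sp3–sp2 cross-coupling, in which zinc inserts into the primary C–I bond and the ketone-tolerant alkylzinc iodide couples with the aryl iodide under Pd/SPhos, a catalyst suited to di-ortho-substituted aryl halides that suppresses β-hydride elimination; the stereocenter β to the metal is untouched.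

Step 10
Reactants: 16 1-[4,6-bis(tert-butyldimethylsilyloxy)-2-(methoxymethoxy)-3-{[(1R)-2,6,6-trimethylcyclohex-2-en-1-yl]methyl}phenyl]ethanone
Product: 17 1-[4,6-dihydroxy-2-(methoxymethoxy)-3-{[(1R)-2,6,6-trimethylcyclohex-2-en-1-yl]methyl}phenyl]ethanone
Conditions: TBAF (2.2 equiv), AcOH (2.2 equiv), THF, 0 °C
Reagents that add atoms: none
Why: Fluoride-mediated desilylation with buffered TBAF removes both aryl TBS ethers without affecting the MOM ether, the ketone or the alkene.

Step 11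
Reactants: 17 1-[4,6-dihydroxy-2-(methoxymethoxy)-3-{[(1R)-2,6,6-trimethylcyclohex-2-en-1-yl]methyl}phenyl]ethanone
Product: 18 1-[6-hydroxy-2,4-bis(methoxymethoxy)-3-{[(1R)-2,6,6-trimethylcyclohex-2-en-1-yl]methyl}phenyl]ethanone
Conditions: MOMCl (1.05 equiv), i-Pr2NEt, CH2Cl2, 0 °C
Reagents that add atoms: chloromethyl methyl ether, COCCl
Why: Chemoselective O-alkylation of the non-chelated 4-OH, while the 6-OH is held back by its hydrogen bond to the carbonyl; this leaves free exactly the oxygen para to the terpenylmethyl group, which must become pyranone O-1 to give the 6- and not the 8-substituted flavonol.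

Step 12
Reactants: 19 4-hydroxybenzaldehyde
Product: 20 4-(methoxymethoxy)benzaldehyde
Conditions: MOMCl, i-Pr2NEt, CH2Cl2, 0 °C→rt
Reagents that add atoms: chloromethyl methyl ether, COCCl
Why: MOM protection of the phenol (Williamson-type O-alkylation) so that the aldehyde is not deactivated as a phenoxide in the aldol step.

Step 13
Reactants: 18 1-[6-hydroxy-2,4-bis(methoxymethoxy)-3-{[(1R)-2,6,6-trimethylcyclohex-2-en-1-yl]methyl}phenyl]ethanone; 20 4-(methoxymethoxy)benzaldehyde
Product: 21 (2E)-1-[6-hydroxy-2,4-bis(methoxymethoxy)-3-{[(1R)-2,6,6-trimethylcyclohex-2-en-1-yl]methyl}phenyl]-3-[4-(methoxymethoxy)phenyl]prop-2-en-1-one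
Conditions: KOH (50% aq.), EtOH, rt, 24–48 h
Reagents that add atoms: none
Why: Claisen–Schmidt (crossed aldol) condensation of the methyl ketone with the non-enolisable aldehyde followed by dehydration gives the thermodynamically favoured (E)-chalcone; MOM ethers and the isolated alkene are stable to KOH.

Step 14
Reactants: 21 (2E)-1-[6-hydroxy-2,4-bis(methoxymethoxy)-3-{[(1R)-2,6,6-trimethylcyclohex-2-en-1-yl]methyl}phenyl]-3-[4-(methoxymethoxy)phenyl]prop-2-en-1-one
Product: 22 3-hydroxy-5,7-bis(methoxymethoxy)-2-[4-(methoxymethoxy)phenyl]-6-{[(1R)-2,6,6-trimethylcyclohex-2-en-1-yl]methyl}-4H-chromen-4-one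
Conditions: 30% H2O2, NaOH (aq.), MeOH, 0 °C→rt
Reagents that add atoms: hydrogen peroxide, OO
Why: Algar–Flynn–Oyamada reaction, in which alkaline hydrogen peroxide oxidatively cyclises the 2'-hydroxychalcone to the 3-hydroxyflavone and forms the pyranone ring, while the electron-rich trisubstituted ring alkene is inert to this nucleophilic oxidant.

Step 15
Reactants: 22 3-hydroxy-5,7-bis(methoxymethoxy)-2-[4-(methoxymethoxy)phenyl]-6-{[(1R)-2,6,6-trimethylcyclohex-2-en-1-yl]methyl}-4H-chromen-4-one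
Product: 23 Ugonin G (3,5,7-trihydroxy-2-(4-hydroxyphenyl)-6-{[(1R)-2,6,6-trimethylcyclohex-2-en-1-yl]methyl}-4H-chromen-4-one)
Conditions: HCl (ca. 1.5 M), MeOH/THF, rt→40 °C
Reagents that add atoms: none
Why: Acid-catalysed acetal methanolysis removes the three aryl MOM ethers under dilute, mild conditions of the kind used for prenyl-type trisubstituted alkenes next to phenols, so the alkene should neither migrate nor cyclise onto the 5- or 7-OH and the stereocenter is untouched.

**Compound list**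
1 | isobutyraldehyde (2-methylpropanal) | CC(C)C=O | starting material
2 | ethyl vinyl ketone (pent-1-en-3-one) | CCC(=O)C=C | starting material
3 | 2,2-dimethyl-5-oxoheptanal | CCC(=O)CCC(C)(C)C=O | intermediate
4 | 2,4,4-trimethylcyclohex-2-en-1-one | CC1=CC(C)(C)CCC1=O | intermediate
5 | (1S)-2,4,4-trimethylcyclohex-2-en-1-ol | CC1=CC(C)(C)CC[C@@H]1O | intermediate
6 | tributyl(iodomethyl)stannane | CCCC[Sn](CCCC)(CCCC)CI | starting material
7 | tributyl({[(1S)-2,4,4-trimethylcyclohex-2-en-1-yl]oxy}methyl)stannane | CC1=CC(C)(C)CC[C@@H]1OC[Sn](CCCC)(CCCC)CCCC | intermediate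
8 | {[(1S)-2,4,4-trimethylcyclohex-2-en-1-yl]oxy}methyllithium | CC1=CC(C)(C)CC[C@@H]1OC[Li] | intermediate
9 | [(1R)-2,6,6-trimethylcyclohex-2-en-1-yl]methanol ((R)-α-cyclogeraniol) | CC1=CCCC(C)(C)[C@H]1CO | intermediate
10 | (6R)-6-(iodomethyl)-1,5,5-trimethylcyclohex-1-ene | CC1=CCCC(C)(C)[C@H]1CI | intermediate
11 | 2,4,6-trihydroxyacetophenone | CC(=O)c1c(O)cc(O)cc1O | starting material
12 | 1-[2,4-bis(tert-butyldimethylsilyloxy)-6-hydroxyphenyl]ethanone | CC(=O)c1c(O)cc(O[Si](C)(C)C(C)(C)C)cc1O[Si](C)(C)C(C)(C)C | intermediate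
13 | 1-[4,6-bis(tert-butyldimethylsilyloxy)-2-hydroxy-3-iodophenyl]ethanone | CC(=O)c1c(O)c(I)c(O[Si](C)(C)C(C)(C)C)cc1O[Si](C)(C)C(C)(C)C | intermediate
14 | 1-[4,6-bis(tert-butyldimethylsilyloxy)-3-iodo-2-(methoxymethoxy)phenyl]ethanone | CC(=O)c1c(OCOC)c(I)c(O[Si](C)(C)C(C)(C)C)cc1O[Si](C)(C)C(C)(C)C | intermediate
15 | iodo{[(1R)-2,6,6-trimethylcyclohex-2-en-1-yl]methyl}zinc | CC1=CCCC(C)(C)[C@H]1C[Zn]I | intermediate
16 | 1-[4,6-bis(tert-butyldimethylsilyloxy)-2-(methoxymethoxy)-3-{[(1R)-2,6,6-trimethylcyclohex-2-en-1-yl]methyl}phenyl]ethanone | CC1=CCCC(C)(C)[C@H]1Cc1c(OCOC)c(C(C)=O)c(O[Si](C)(C)C(C)(C)C)cc1O[Si](C)(C)C(C)(C)C | intermediate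
17 | 1-[4,6-dihydroxy-2-(methoxymethoxy)-3-{[(1R)-2,6,6-trimethylcyclohex-2-en-1-yl]methyl}phenyl]ethanone | CC1=CCCC(C)(C)[C@H]1Cc1c(OCOC)c(C(C)=O)c(O)cc1O | intermediate
18 | 1-[6-hydroxy-2,4-bis(methoxymethoxy)-3-{[(1R)-2,6,6-trimethylcyclohex-2-en-1-yl]methyl}phenyl]ethanone | CC1=CCCC(C)(C)[C@H]1Cc1c(OCOC)c(C(C)=O)c(O)cc1OCOC | intermediate
19 | 4-hydroxybenzaldehyde | O=Cc1ccc(O)cc1 | starting material
20 | 4-(methoxymethoxy)benzaldehyde | COCOc1ccc(C=O)cc1 | intermediate
21 | (2E)-1-[6-hydroxy-2,4-bis(methoxymethoxy)-3-{[(1R)-2,6,6-trimethylcyclohex-2-en-1-yl]methyl}phenyl]-3-[4-(methoxymethoxy)phenyl]prop-2-en-1-one | CC1=CCCC(C)(C)[C@H]1Cc1c(OCOC)c(C(=O)/C=C/c2ccc(OCOC)cc2)c(O)cc1OCOC | intermediate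
22 | 3-hydroxy-5,7-bis(methoxymethoxy)-2-[4-(methoxymethoxy)phenyl]-6-{[(1R)-2,6,6-trimethylcyclohex-2-en-1-yl]methyl}-4H-chromen-4-one | CC1=CCCC(C)(C)[C@H]1Cc1c(OCOC)cc2oc(-c3ccc(OCOC)cc3)c(O)c(=O)c2c1OCOC | intermediate
23 | Ugonin G | CC1=CCCC(C)(C)[C@H]1Cc1c(O)cc2oc(-c3ccc(O)cc3)c(O)c(=O)c2c1O | target

**Totals**
Total step count: 15. Longest linear sequence: 11 steps (1, 2, 3, 4, 5, 9, 10, 11, 13, 14, 15).

**Three steps most likely to fail**

Step 4 (Wittig–Still rearrangement). The [2,3] shift has to form a C–C bond next to a quaternary carbon and can lose out to the [1,2]-Wittig shift. The fallback sets out from 5 and comes back at 10. Johnson–Claisen rearrangement of 5 (triethyl orthoacetate, cat. propionic acid, 140 °C) gives, by the same suprafacial 1,3-chirality transfer but through a [3,3] shift, ethyl [(1R)-2,6,6-trimethylcyclohex-2-en-1-yl]acetate F1. Saponification (LiOH, THF/H2O) gives [(1R)-2,6,6-trimethylcyclohex-2-en-1-yl]acetic acid F2. DCC coupling with N-hydroxypyridine-2-thione gives the Barton ester 2-thioxopyridin-1(2H)-yl [(1R)-2,6,6-trimethylcyclohex-2-en-1-yl]acetate F3. Its photolysis in the presence of iodoform (radical decarboxylative iodination) delivers iodide 10, so steps 3–5 are bypassed.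

Step 9 (Negishi coupling). A β-branched alkylzinc has to couple with a di-ortho-substituted, electron-rich aryl iodide; slow transmetalation or β-hydride elimination would lower the yield or erode the stereocenter. The fallback sets out from 10 (with 14) and comes back at 16. Iodine–lithium exchange on 10 (t-BuLi, 2 equiv, Et2O, −78 °C) and trapping with B-methoxy-9-BBN gives lithium B-methoxy-B-{[(1R)-2,6,6-trimethylcyclohex-2-en-1-yl]methyl}-9-borabicyclo[3.3.1]nonan-9-uide F4. This is used directly in a B-alkyl Suzuki–Miyaura coupling with 14 (Pd(dppf)Cl2, K3PO4, DMF/THF, 50 °C) to give 16.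

Step 14 (Algar–Flynn–Oyamada). 2'-Hydroxychalcones with a 6'-alkoxy group can divert to aurones. The fallback sets out from 18 and comes back at 22, building the flavone without a chalcone and oxidising C-3 afterwards. Pinnick oxidation of 20 (NaClO2, NaH2PO4, 2-methyl-2-butene) gives 4-(methoxymethoxy)benzoic acid F5. EDC/DMAP esterification of the phenol of 18 gives 2-acetyl-3,5-bis(methoxymethoxy)-4-{[(1R)-2,6,6-trimethylcyclohex-2-en-1-yl]methyl}phenyl 4-(methoxymethoxy)benzoate F6. Baker–Venkataraman rearrangement (LiHMDS, THF, −78→0 °C) gives 1-[6-hydroxy-2,4-bis(methoxymethoxy)-3-{[(1R)-2,6,6-trimethylcyclohex-2-en-1-yl]methyl}phenyl]-3-[4-(methoxymethoxy)phenyl]propane-1,3-dione F7. Buffered cyclodehydration (NaOAc, AcOH, 80 °C) gives 5,7-bis(methoxymethoxy)-2-[4-(methoxymethoxy)phenyl]-6-{[(1R)-2,6,6-trimethylcyclohex-2-en-1-yl]methyl}-4H-chromen-4-one F8; the MOM ethers may partly cleave here and would then need re-installing. C-3 lithiation of the flavone (LDA, THF, −78 °C), trapping with B(OMe)3 and oxidation of the boronate (H2O2, aq. NaHCO3) gives 22.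

**Further compounds**
F1 | step 4 | ethyl [(1R)-2,6,6-trimethylcyclohex-2-en-1-yl]acetate | CC1=CCCC(C)(C)[C@H]1CC(=O)OCC
F2 | step 4 | [(1R)-2,6,6-trimethylcyclohex-2-en-1-yl]acetic acid | CC1=CCCC(C)(C)[C@H]1CC(=O)O
F3 | step 4 | 2-thioxopyridin-1(2H)-yl [(1R)-2,6,6-trimethylcyclohex-2-en-1-yl]acetate | CC1=CCCC(C)(C)[C@H]1CC(=O)On1ccccc1=S
F4 | step 9 | lithium B-methoxy-B-{[(1R)-2,6,6-trimethylcyclohex-2-en-1-yl]methyl}-9-borabicyclo[3.3.1]nonan-9-uide | CC1=CCCC(C)(C)[C@H]1C[B-]1(OC)C2CCCC1CCC2.[Li+]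
F5 | step 14 | 4-(methoxymethoxy)benzoic acid | COCOc1ccc(C(=O)O)cc1
F6 | step 14 | 2-acetyl-3,5-bis(methoxymethoxy)-4-{[(1R)-2,6,6-trimethylcyclohex-2-en-1-yl]methyl}phenyl 4-(methoxymethoxy)benzoate | CC1=CCCC(C)(C)[C@H]1Cc1c(OCOC)c(C(C)=O)c(OC(=O)c2ccc(OCOC)cc2)cc1OCOC
F7 | step 14 | 1-[6-hydroxy-2,4-bis(methoxymethoxy)-3-{[(1R)-2,6,6-trimethylcyclohex-2-en-1-yl]methyl}phenyl]-3-[4-(methoxymethoxy)phenyl]propane-1,3-dione | CC1=CCCC(C)(C)[C@H]1Cc1c(OCOC)c(C(=O)CC(=O)c2ccc(OCOC)cc2)c(O)cc1OCOC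
F8 | step 14 | 5,7-bis(methoxymethoxy)-2-[4-(methoxymethoxy)phenyl]-6-{[(1R)-2,6,6-trimethylcyclohex-2-en-1-yl]methyl}-4H-chromen-4-one | CC1=CCCC(C)(C)[C@H]1Cc1c(OCOC)cc2oc(-c3ccc(OCOC)cc3)cc(=O)c2c1OCOC
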